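# Proposed total synthesis of CNP0262962.1 (compound 25)

**Conventions.** Atom locants C1–C15 follow cadinane numbering and are kept for every intermediate: ring A = C1–C2–C3–C4=C5–C6, ring B = C1–C10–C9–C8–C7–C6, C14 on C10, C15 on C4, C11/C12/C13 on C7. In the bicyclo[2.2.2]octane names of 10–12 and 17–19 the name locants 1, 2, 3, 4, 5, 6, 7, 8 are cadinane atoms C4, C9, C10, C1, C6, C5, C3, C2.

**Remark on the chemistry (one assumption).** The Pd/formate hydride opening of the alkynyl oxirane in step 10 is taken to follow the anti-SN2' course usual for this reaction class; this fixes the choice of (S)-13.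

**Principal compound numbers.** 1 (R)-carvone; 5 silyloxy enone; 9 silyloxy diene; 12 bicyclo[2.2.2]octenone; 13 (S)-2-methylglycidol; 15 alkynyl oxirane; 17 alkynyl carbinol; 18 allenyl carbinol; 21 cis-decalin ketone; 23 triol; 25 target.

## Analysis of the target

Compound 25 is a cadinane-type triester built on a cis-fused Δ4-octalin, with methyl groups on C4 and C10 and an exocyclic tetrasubstituted C7=C11 alkene that carries C13H3 and C12H2–OCHO. It has five stereocentres (1S,3R,6S,9R,10R): H-1 and H-6 are cis, the C3 acetate and both ring-B bonds at C1 and C6 lie on the same face of ring A, and on ring B the C10 methyl and C9 acetate are trans. The C7=C11 alkene is E (C12 cis to C8, C13 cis to C6); its two C11 substituents differ only by one oxygen, so neither sterics nor thermodynamics can set the geometry and a mechanism must. C6–H is doubly allylic between C4=C5 and C7=C11, so the skipped diene can drift into conjugation, and the formate must be told apart from two acetates. At C1, C6 and C10 the target is antipodal to the amorphanes of the artemisinic acid series. The feature that the strategy uses is the array O–C9–C8–C7–C6–C5=C4, a 5-en-1-one (oxy-Cope) retron that spans both rings, with C7 bearing an exocyclic alkene (the allenyl variant). Cutting C6–C7 and joining C9–C4 turns the cis-decalin into a bicyclo[2.2.2]octene whose six-membered ring C9–C10–C1–C2–C3–C4 is the ring of (R)-carvone, with C3–O standing where the isopropenyl group was.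

## Retrosynthetic reasoning

**Ester stage (25 ⇒ 23 ⇒ 21).** The three esters are removed first. The formate goes on the only primary hydroxyl of triol 23 and the acetates on the two secondary ones, so no protecting group is needed at the end. The C9 carbinol is traced to ketone 21, because on the cis-decalin the convex face delivers hydride to give the equatorial 9α-alcohol.

**Key disconnection (21 ⇒ 18).** The C6–C7 bond is cut and C9–C4 is re-joined (retro-oxy-Cope). This is the only cut that removes the ring fusion stereocentre C6, the skipped diene and the exocyclic alkene at once. The precursor 18 is a bicyclo[2.2.2]octenol in which C1, C3 and C10 are fixed on a rigid cage. The forward reaction has to form C6–C7 on the face that gives the cis fusion and turn the allene axis of 18 into the E geometry of C7=C11.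

**Allene (18 ⇒ 17 ⇒ 12 + 15).** The allene is cut at C8–H and traced to the alkynyl oxirane in 17, so that a stereospecific SN2' hydride delivery converts the C11 stereocentre into the axis and leaves the oxygen on C12. The C9–C8 bond is then cut to ketone 12 and alkyne 15. The forward addition must come from the face of C9=O that is turned to the C5=C6 bridge.

**Bicycle (12 ⇒ 9).** The C4–C5 and C1–C6 bonds are cut (retro-[4+2] with a two-carbon acetylene equivalent). The gain is that C5 and C6 arrive as an unsubstituted alkene and both bridgeheads are set by approach anti to the C3 silyloxy group of diene 9.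

**Ring carbons (9 ⇒ 7 ⇒ 5 ⇒ 1).** The C4–C15 bond is cut (α′-methylation). The C3–O bond is traced to the isopropenyl-bearing carbon of 1 by oxidative excision of the side chain with retention, so that the one stereocentre of the chiral pool controls all others.

**C5 fragment (15 ⇒ 13).** The alkyne carbon C8 is cut from the aldehyde derived from 13; the quaternary epoxide carbon cannot epimerise.

## Alternatives that were turned down

**Alternative 1:** (textbook) Ring A is disconnected at C1–C2 and C5–C6. The forward key step is an intermolecular Diels–Alder reaction of the enone A1 with the silyloxy diene A2 to the cis-octalone A3, followed by enone formation, reduction at C3 and olefination of the C7 ketone. It was turned down for three reasons. The C7 ketone is flanked by the C6 methine, so a tetrasubstituted olefination is slow and has no handle for E/Z control between CH3 and CH2OR. C6 is epimerisable next to that ketone, which puts the cis fusion at risk. A1 needs its own asymmetric synthesis, so the route is longer and its hardest problem stays unsolved.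

**Alternative 2:** Only C6–C7 is disconnected, with 1 used as ring A and its isopropenyl group as C10/C14/C9. The forward key step is Pd(0) ionisation of the C6 carbonate in A4, 6-exo-dig insertion of C7≡C11 into the allyl–Pd bond, and capture of the vinyl–Pd by a methyl-metal reagent. This sets C6 and the alkene geometry by syn-carbopalladation. It was turned down because 1 must first be oxidised at its γ-carbon (C6). C10 and C9 would also have to be set on an open side chain by hydroboration and propargylation, each with weak 1,2-induction. In addition, the cascade competes with direct allyl–methyl coupling and with diene formation.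

**Alternative 3:** Relay from the amorphane pool: artemisinic acid A5 already has the cis-fused Δ4 skeleton. The forward route would need allylic oxidation at C3, oxidation of the unactivated C9 methylene, and migration of the side-chain alkene to C7=C11 with reduction to the C12 alcohol. It was turned down because A5 has the mirror-image configuration at C1, C6 and C10, so it would lead to A6, the enantiomer of 25. No reagent is selective for C9–H either.

Key step: step 11

## Route

Step 1
Reactants: 1 (R)-carvone
Product: 3 (R)-5-acetoxy-2-methylcyclohex-2-en-1-one, via methoxy hydroperoxide 2 (not isolated)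
Conditions: O3, CH2Cl2/MeOH, −78 °C; then Ac2O, Et3N, DMAP (cat.), 0 → 23 °C
Reagents that add atoms: ozone O=[O+][O-]; methanol CO
Why: Ozone cleaves the electron-rich isopropenyl alkene in preference to the enone alkene and methanol traps the carbonyl oxide as 2; its peracetate undergoes Criegee rearrangement, in which the ring carbon migrates to oxygen with retention, so the carvone stereocentre becomes C3–O. The acetyl group of 3 is the former C(CH3) unit of the isopropenyl group.

Step 2
Reactants: 3 (R)-5-acetoxy-2-methylcyclohex-2-en-1-one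
Product: 4 (R)-5-hydroxy-2-methylcyclohex-2-en-1-one
Conditions: K2CO3 (cat.), MeOH, 0 °C
Reagents that add atoms: none
Why: Mild transesterification removes the acetate; catalytic base and low temperature should keep the β-hydroxy ketone from E1cB elimination and aromatisation.

Step 3
Reactants: 4 (R)-5-hydroxy-2-methylcyclohex-2-en-1-one
Product: 5 (R)-5-(tert-butyldimethylsilyloxy)-2-methylcyclohex-2-en-1-one
Conditions: TBSCl, imidazole, DMF, 23 °C
Reagents that add atoms: tert-butyldimethylsilyl chloride CC(C)(C)[Si](C)(C)Cl
Why: Standard silylation; the silyl ether is a poor β-leaving group, survives the enolate and organometallic steps, and later shields one face of the diene and of the C9 ketone.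

Step 4
Reactants: 5 (R)-5-(tert-butyldimethylsilyloxy)-2-methylcyclohex-2-en-1-one
Product: 7 (5R,6S)-5-(tert-butyldimethylsilyloxy)-2,6-dimethylcyclohex-2-en-1-one, via lithium enolate 6 (not isolated)
Conditions: LDA, THF, −78 °C; MeI, −78 → −20 °C
Reagents that add atoms: iodomethane CI
Why: Kinetic α′-deprotonation gives the cross-conjugated enolate 6, which is methylated trans to the silyloxy group; this installs C15 on the future C4. The new centre becomes planar again in step 5, so its configuration does not matter.

Step 5
Reactants: 7 (5R,6S)-5-(tert-butyldimethylsilyloxy)-2,6-dimethylcyclohex-2-en-1-one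
Product: 9 (R)-6-(tert-butyldimethylsilyloxy)-1,3-dimethyl-2-(trimethylsilyloxy)cyclohexa-1,3-diene, via lithium dienolate 8 (not isolated)
Conditions: LDA, THF, −78 °C; TMSCl/Et3N, −78 → 0 °C; non-aqueous work-up
Reagents that add atoms: chlorotrimethylsilane C[Si](C)(C)Cl
Why: A second kinetic α′-deprotonation and O-silylation give the electron-rich 2-silyloxy-1,3-diene for a normal-demand Diels–Alder reaction; the low temperature should prevent β-elimination of silyloxide.

Step 6
Reactants: 9 (R)-6-(tert-butyldimethylsilyloxy)-1,3-dimethyl-2-(trimethylsilyloxy)cyclohexa-1,3-diene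
Product: 12 (1S,3R,4S,7R)-7-(tert-butyldimethylsilyloxy)-1,3-dimethylbicyclo[2.2.2]oct-5-en-2-one, via sulfoxide cycloadduct 10 (not isolated), via bicyclic silyl enol ether 11 (not isolated)
Conditions: phenyl vinyl sulfoxide, CaCO3 (buffer), toluene, 110 °C (sealed); then NaOMe (cat.), MeOH, 23 °C; C10 epimers separated, the minor one re-equilibrated
Reagents that add atoms: phenyl vinyl sulfoxide C=CS(=O)c1ccccc1
Why: Diels–Alder reaction with the sulfoxide as acetylene equivalent should occur anti to the C3 silyloxy group, which sets the bridgeheads C4 and C1; thermal syn-elimination of sulfenic acid can only run toward C5 (the bridgehead is excluded) and gives the C5=C6 bridge. Methanolysis of the silyl enol ether and base equilibration at C10, the only enolisable position, should favour the methyl group syn to the C5=C6 bridge, where it avoids the 1,3-contact with C2–H.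

Step 7
Reactants: 13 (S)-2-methylglycidol
Product: 14 (R)-2-methyloxirane-2-carbaldehyde
Conditions: TEMPO (cat.), PhI(OAc)2, CH2Cl2, 0 → 23 °C; used as solution
Reagents that add atoms: none
Why: Oxoammonium oxidation of the primary alcohol stops at the aldehyde under non-basic conditions; the quaternary α-carbon cannot epimerise.

Step 8
Reactants: 14 (R)-2-methyloxirane-2-carbaldehyde
Product: 15 (S)-2-ethynyl-2-methyloxirane
Conditions: dimethyl (1-diazo-2-oxopropyl)phosphonate, K2CO3, MeOH, 0 → 23 °C; distilled into THF
Reagents that add atoms: dimethyl (1-diazo-2-oxopropyl)phosphonate COP(=O)(OC)C(=[N+]=[N-])C(C)=O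
Why: Ohira–Bestmann homologation adds the terminal alkyne carbon (future C8) under mild base that the 2,2-disubstituted oxirane should tolerate; the stereocentre is not touched.

Step 9
Reactants: 15 (S)-2-ethynyl-2-methyloxirane; 12 (1S,3R,4S,7R)-7-(tert-butyldimethylsilyloxy)-1,3-dimethylbicyclo[2.2.2]oct-5-en-2-one
Product: 17 (1S,2R,3R,4S,7R)-7-(tert-butyldimethylsilyloxy)-1,3-dimethyl-2-{[(2S)-2-methyloxiran-2-yl]ethynyl}bicyclo[2.2.2]oct-5-en-2-ol, via lithium acetylide 16 (not isolated)
Conditions: 15, n-BuLi, THF, −78 °C; anhydrous CeCl3; then 12, −78 → −40 °C; aq. NH4Cl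
Reagents that add atoms: none
Why: 1,2-Addition of the small, weakly basic cerium-modified acetylide should suppress enolisation at C10. The face of C9=O turned to the ethano bridge is blocked by the syn-1,3 C3 silyloxy group, so attack should come from the side of the C5=C6 bridge and place the alkynyl group syn to that alkene, as the [3,3] shift requires.

Step 10
Reactants: 17 (1S,2R,3R,4S,7R)-7-(tert-butyldimethylsilyloxy)-1,3-dimethyl-2-{[(2S)-2-methyloxiran-2-yl]ethynyl}bicyclo[2.2.2]oct-5-en-2-ol
Product: 18 (1S,2R,3R,4S,7R)-7-(tert-butyldimethylsilyloxy)-2-[(Ra)-4-hydroxy-3-methylbuta-1,2-dien-1-yl]-1,3-dimethylbicyclo[2.2.2]oct-5-en-2-ol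
Conditions: Pd2(dba)3·CHCl3 (cat.), n-Bu3P (cat.), HCO2NH4, THF, 23 °C
Reagents that add atoms: none
Why: Pd(0) opens the alkynyl oxirane in an anti-SN2' sense to an allenylpalladium alkoxide, formate delivers hydride to palladium, and reductive elimination with retention places H on C8 (Pd-catalysed hydrogenolysis of propargylic electrophiles). The C11 centre is thereby transferred to the (Ra) allene axis and the oxygen stays on C12 as the primary alcohol.

Step 11
Reactants: 18 (1S,2R,3R,4S,7R)-7-(tert-butyldimethylsilyloxy)-2-[(Ra)-4-hydroxy-3-methylbuta-1,2-dien-1-yl]-1,3-dimethylbicyclo[2.2.2]oct-5-en-2-ol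
Product: 21 (1S,3R,6S,10R,7(11)E)-3-(tert-butyldimethylsilyloxy)-12-hydroxycadina-4,7(11)-dien-9-one, via dipotassium dialkoxide 19 (not isolated), via dipotassium dienolate 20 (not isolated)
Conditions: KH (3 equiv), 18-crown-6, THF, 0 → 40 °C; cannulated into AcOH/THF at −78 °C
Reagents that add atoms: none
Why: KH with 18-crown-6 generates the free C9 alkoxide, which weakens the C9–C4 bond; the 1,5-diene C7=C8–C9–C4–C5=C6 then undergoes a [3,3] shift through the boat transition state that the bicycle enforces, breaking C9–C4 and forming C6–C7. The closest known reaction type is the anionic oxy-Cope rearrangement of 2-vinyl- and 2-allenylbicyclo[2.2.2]oct-5-en-2-ols to cis-fused octalones. Ring B (C1–C10–C9–C8–C7–C6) is closed by this concerted sigmatropic C6–C7 bond formation, while the carvone ring is opened and C1–C2–C3–C4 with C5 and C6 become ring A with the alkene already at C4=C5. C6 is the only new stereocentre: C7 can reach C6 only on the face of the C5=C6 bridge that is turned to the C9–C10 bridge, which is the face cis to the C1–C10 bond, so the cis fusion follows from geometry. The C7=C11 π bond is a spectator, and the C11 substituent on the side of the approaching C6 ends up cis to C6; with the (Ra) allene this is the methyl group, so CH2OH ends up cis to C8 (E). C1, C3 and C10 are carried through unchanged. The step needs the rearrangement to outrun 5-endo addition of an alkoxide to the allene and 1,5-silyl migration; release of cage strain, the sp carbon of the allene and formation of the conjugated dienolate 20 should secure this. Kinetic protonation of 20 at C8 on cold acidic quench keeps C7=C11 out of conjugation.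

Step 12
Reactants: 21 (1S,3R,6S,10R,7(11)E)-3-(tert-butyldimethylsilyloxy)-12-hydroxycadina-4,7(11)-dien-9-one
Product: 22 (1S,3R,6S,9R,10R,7(11)E)-3-(tert-butyldimethylsilyloxy)cadina-4,7(11)-diene-9,12-diol
Conditions: NaBH4, CeCl3·7H2O, MeOH, −78 °C
Reagents that add atoms: none
Why: Luche reduction is fast at −78 °C and should consume the β,γ-unsaturated ketone before it can isomerise. Hydride should attack axially from the convex β-face, where only H-1 is axial and C7 is sp2, to give the equatorial 9α-alcohol trans to the C10 methyl group.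

Step 13
Reactants: 22 (1S,3R,6S,9R,10R,7(11)E)-3-(tert-butyldimethylsilyloxy)cadina-4,7(11)-diene-9,12-diol
Product: 23 (1S,3R,6S,9R,10R,7(11)E)-cadina-4,7(11)-diene-3,9,12-triol
Conditions: TBAF, THF, 0 → 23 °C
Reagents that add atoms: none
Why: Fluoride cleaves the secondary silyl ether; no ester is present yet, so the basic reagent does no harm.

Step 14
Reactants: 23 (1S,3R,6S,9R,10R,7(11)E)-cadina-4,7(11)-diene-3,9,12-triol
Product: 24 (1S,3R,6S,9R,10R,7(11)E)-3,9-dihydroxycadina-4,7(11)-dien-12-yl formate
Conditions: 2,2,2-trifluoroethyl formate, THF, 23 °C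
Reagents that add atoms: 2,2,2-trifluoroethyl formate O=COCC(F)(F)F
Why: Transformylation with this mild activated formate is selective for primary over secondary alcohols, so only the C12 hydroxyl should react.

Step 15
Reactants: 24 (1S,3R,6S,9R,10R,7(11)E)-3,9-dihydroxycadina-4,7(11)-dien-12-yl formate
Product: 25 (1S,3R,6S,9R,10R,7(11)E)-3,9-diacetoxycadina-4,7(11)-dien-12-yl formate
Conditions: Ac2O, pyridine, 23 °C (no DMAP)
Reagents that add atoms: acetic anhydride CC(=O)OC(C)=O
Why: Both secondary hydroxyls are acetylated; nucleophilic catalysts are left out so that the formate is not transferred or exchanged.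

## Compound list

1 | (R)-(−)-carvone | CC1=CC[C@H](CC1=O)C(C)=C | starting material
2 | (5R)-5-(1-hydroperoxy-1-methoxyethyl)-2-methylcyclohex-2-en-1-one (both epimers at the peroxyketal carbon) | CC1=CC[C@H](CC1=O)C(C)(OC)OO | intermediate (not isolated)
3 | (R)-5-acetoxy-2-methylcyclohex-2-en-1-one | CC1=CC[C@H](CC1=O)OC(C)=O | intermediate
4 | (R)-5-hydroxy-2-methylcyclohex-2-en-1-one | CC1=CC[C@H](CC1=O)O | intermediate
5 | (R)-5-(tert-butyldimethylsilyloxy)-2-methylcyclohex-2-en-1-one | CC1=CC[C@H](CC1=O)O[Si](C)(C)C(C)(C)C | intermediate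
6 | lithium cross-conjugated enolate of 5 | [Li+].CC1=CC[C@H](C=C1[O-])O[Si](C)(C)C(C)(C)C | intermediate (not isolated)
7 | (5R,6S)-5-(tert-butyldimethylsilyloxy)-2,6-dimethylcyclohex-2-en-1-one | CC1=CC[C@@H](O[Si](C)(C)C(C)(C)C)[C@H](C)C1=O | intermediate
8 | lithium dienolate of 7 | [Li+].CC1=CC[C@@H](O[Si](C)(C)C(C)(C)C)C(C)=C1[O-] | intermediate (not isolated)
9 | (R)-6-(tert-butyldimethylsilyloxy)-1,3-dimethyl-2-(trimethylsilyloxy)cyclohexa-1,3-diene | CC1=CC[C@@H](O[Si](C)(C)C(C)(C)C)C(C)=C1O[Si](C)(C)C | intermediate
10 | Diels–Alder adduct, 7-(tert-butyldimethylsilyloxy)-1,3-dimethyl-5-(phenylsulfinyl)-2-(trimethylsilyloxy)bicyclo[2.2.2]oct-2-ene (mixture at C–S and at sulfur) | C[C@]12CC(S(=O)c3ccccc3)[C@H](C[C@H]1O[Si](C)(C)C(C)(C)C)C(C)=C2O[Si](C)(C)C | intermediate (not isolated)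
11 | 7-(tert-butyldimethylsilyloxy)-1,3-dimethyl-2-(trimethylsilyloxy)bicyclo[2.2.2]octa-2,5-diene, silyloxy group anti to the new etheno bridge | C[C@]12C=C[C@H](C[C@H]1O[Si](C)(C)C(C)(C)C)C(C)=C2O[Si](C)(C)C | intermediate (not isolated)
12 | (1S,3R,4S,7R)-7-(tert-butyldimethylsilyloxy)-1,3-dimethylbicyclo[2.2.2]oct-5-en-2-one (3-methyl syn to the C5=C6 bridge) | C[C@]12C=C[C@H](C[C@H]1O[Si](C)(C)C(C)(C)C)[C@@H](C)C2=O | intermediate
13 | (S)-2-methylglycidol | OC[C@@]1(C)CO1 | starting material
14 | (R)-2-methyloxirane-2-carbaldehyde | O=C[C@@]1(C)CO1 | intermediate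
15 | (S)-2-ethynyl-2-methyloxirane | C#C[C@@]1(C)CO1 | intermediate
16 | lithium acetylide of 15 | [Li+].[C-]#C[C@@]1(C)CO1 | intermediate (not isolated)
17 | (1S,2R,3R,4S,7R)-7-(tert-butyldimethylsilyloxy)-1,3-dimethyl-2-{[(2S)-2-methyloxiran-2-yl]ethynyl}bicyclo[2.2.2]oct-5-en-2-ol | C[C@]12C=C[C@H](C[C@H]1O[Si](C)(C)C(C)(C)C)[C@@H](C)[C@@]2(O)C#C[C@@]3(C)CO3 | intermediate
18 | (1S,2R,3R,4S,7R)-7-(tert-butyldimethylsilyloxy)-2-[(Ra)-4-hydroxy-3-methylbuta-1,2-dien-1-yl]-1,3-dimethylbicyclo[2.2.2]oct-5-en-2-ol (viewed from C8 to C11: C9 at 12, CH3 at 3, CH2OH at 9 o'clock) | C[C@]12C=C[C@H](C[C@H]1O[Si](C)(C)C(C)(C)C)[C@@H](C)[C@@]2(O)C=[C@]=C(C)CO | intermediate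
19 | dipotassium dialkoxide of 18 | [K+].[K+].C[C@]12C=C[C@H](C[C@H]1O[Si](C)(C)C(C)(C)C)[C@@H](C)[C@@]2([O-])C=[C@]=C(C)C[O-] | intermediate (not isolated)
20 | dipotassium C9 dienolate/C12 alkoxide of 21 | [K+].[K+].CC(C)(C)[Si](C)(C)O[C@@H]1C[C@@H]2[C@@H](C)C([O-])=C/C(=C(/C)C[O-])[C@@H]2C=C1C | intermediate (not isolated)
21 | (1S,3R,6S,10R,7(11)E)-3-(tert-butyldimethylsilyloxy)-12-hydroxycadina-4,7(11)-dien-9-one | CC(C)(C)[Si](C)(C)O[C@@H]1C[C@@H]2[C@@H](C)C(=O)C/C(=C(/C)CO)[C@@H]2C=C1C | intermediate
22 | (1S,3R,6S,9R,10R,7(11)E)-3-(tert-butyldimethylsilyloxy)cadina-4,7(11)-diene-9,12-diol | CC(C)(C)[Si](C)(C)O[C@@H]1C[C@@H]2[C@@H](C)[C@H](O)C/C(=C(/C)CO)[C@@H]2C=C1C | intermediate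
23 | (1S,3R,6S,9R,10R,7(11)E)-cadina-4,7(11)-diene-3,9,12-triol | O[C@@H]1C[C@@H]2[C@@H](C)[C@H](O)C/C(=C(/C)CO)[C@@H]2C=C1C | intermediate
24 | (1S,3R,6S,9R,10R,7(11)E)-3,9-dihydroxycadina-4,7(11)-dien-12-yl formate | O[C@@H]1C[C@@H]2[C@@H](C)[C@H](O)C/C(=C(/C)COC=O)[C@@H]2C=C1C | intermediate
25 | (1S,3R,6S,9R,10R,7(11)E)-3,9-diacetoxycadina-4,7(11)-dien-12-yl formate (CNP0262962.1) | CC(=O)O[C@@H]1C[C@@H]2[C@@H](C)[C@H](OC(C)=O)C/C(=C(/C)COC=O)[C@@H]2C=C1C | target

## Step count and least certain steps

Total: 15 steps. Longest linear sequence: 13 steps (steps 1–6 and 9–15); steps 7–8 prepare the C5 fragment 15.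

**Step 11 (key step).** Either alkoxide may add 5-endo to the allene, the silyl group may migrate from O3 to the neighbouring O9 and mask the alkoxide, the rearrangement may be slow because the C10 methyl group sits in the flagpole position of the boat, or the dienolate may be protonated at C11 on quench so that the alkene moves into conjugation. Fallback: set out from 17 and run the alkynyl anionic oxy-Cope rearrangement (KH, 18-crown-6, THF) to the γ,δ-epoxy enone 11,12-epoxy-3-(tert-butyldimethylsilyloxy)cadina-4,7-dien-9-one F1. Reductive opening of the vinylogous epoxy ketone with SmI2 (THF/MeOH, −78 °C) then gives the dienolate, which is protonated at C8, and the route is rejoined at 21. The alkene geometry then rests on rotamer preference about C7–C11 and no longer on chirality transfer, so the minor isomer would have to be removed.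

**Step 6.** Cycloaddition at the fully substituted C4 terminus next to the silyloxy group may be slow, diene 9 may aromatise by loss of silanol at 110 °C, and the equilibrium at C10 may be less one-sided than expected. Fallback: set out from 7 and treat its dienolate 8 with methyl acrylate at −78 °C (anionic double Michael addition) to give the keto ester methyl 7-(tert-butyldimethylsilyloxy)-1,3-dimethyl-2-oxobicyclo[2.2.2]octane-5-carboxylate F2. Saponify with LiOH to the acid F3, and carry out oxidative decarboxylation with Pb(OAc)4/Cu(OAc)2/pyridine in benzene at 80 °C, followed by NaOMe equilibration; the route is rejoined at 12.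

**Step 10.** Palladium may fail to reach C8 next to the quaternary carbinol; direct SN2 hydride delivery would give the alkyne, and erosion of the anti course would mix the allene axis and thus the alkene geometry after step 11. Fallback: set out from 12 and add the lithium acetylide of 2-methylbut-1-en-3-yne to give the enynol F4. Install the axis under ligand control by copper-catalysed 1,4-protoboration (CuCl, chiral bisphosphine, B2pin2, NaOt-Bu, MeOH) to the allenylmethyl boronate F5, and oxidise with NaBO3; the route is rejoined at 18.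

**Step 14.** Formylation of the secondary C3 or C9 hydroxyl may compete with the primary allylic one, or the formyl group may migrate. Fallback: set out from 23 and silylate the primary hydroxyl (TBSCl, imidazole, −20 °C) to the 12-O-silyl diol F6. Acetylate (Ac2O, DMAP) to the diacetate F7, remove the silyl group with HF·pyridine to the primary alcohol F8, and formylate with formic acetic anhydride/pyridine; the route is rejoined at 25.

## Further compounds

F1 | step 11 | (1S,3R,6S,10R)-3-(tert-butyldimethylsilyloxy)-11,12-epoxycadina-4,7-dien-9-one (epoxide carbon as in 15) | CC(C)(C)[Si](C)(C)O[C@@H]1C[C@@H]2[C@@H](C)C(=O)C=C([C@@]3(C)CO3)[C@@H]2C=C1C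
F2 | step 6 | methyl 7-(tert-butyldimethylsilyloxy)-1,3-dimethyl-2-oxobicyclo[2.2.2]octane-5-carboxylate (epimers at C3 and C5) | COC(=O)C1C[C@]2(C)C(=O)C(C)[C@H]1C[C@H]2O[Si](C)(C)C(C)(C)C
F3 | step 6 | 7-(tert-butyldimethylsilyloxy)-1,3-dimethyl-2-oxobicyclo[2.2.2]octane-5-carboxylic acid (epimers at C3 and C5) | OC(=O)C1C[C@]2(C)C(=O)C(C)[C@H]1C[C@H]2O[Si](C)(C)C(C)(C)C
F4 | step 10 | (1S,2R,3R,4S,7R)-7-(tert-butyldimethylsilyloxy)-1,3-dimethyl-2-(3-methylbut-3-en-1-yn-1-yl)bicyclo[2.2.2]oct-5-en-2-ol | C[C@]12C=C[C@H](C[C@H]1O[Si](C)(C)C(C)(C)C)[C@@H](C)[C@@]2(O)C#CC(C)=C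
F5 | step 10 | (1S,2R,3R,4S,7R)-7-(tert-butyldimethylsilyloxy)-1,3-dimethyl-2-[(Ra)-3-methyl-4-(4,4,5,5-tetramethyl-1,3,2-dioxaborolan-2-yl)buta-1,2-dien-1-yl]bicyclo[2.2.2]oct-5-en-2-ol | C[C@]12C=C[C@H](C[C@H]1O[Si](C)(C)C(C)(C)C)[C@@H](C)[C@@]2(O)C=[C@]=C(C)CB3OC(C)(C)C(C)(C)O3
F6 | step 14 | (1S,3R,6S,9R,10R,7(11)E)-12-(tert-butyldimethylsilyloxy)cadina-4,7(11)-diene-3,9-diol | O[C@@H]1C[C@@H]2[C@@H](C)[C@H](O)C/C(=C(/C)CO[Si](C)(C)C(C)(C)C)[C@@H]2C=C1C
F7 | step 14 | (1S,3R,6S,9R,10R,7(11)E)-12-(tert-butyldimethylsilyloxy)cadina-4,7(11)-diene-3,9-diyl diacetate | CC(=O)O[C@@H]1C[C@@H]2[C@@H](C)[C@H](OC(C)=O)C/C(=C(/C)CO[Si](C)(C)C(C)(C)C)[C@@H]2C=C1C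
F8 | step 14 | (1S,3R,6S,9R,10R,7(11)E)-12-hydroxycadina-4,7(11)-diene-3,9-diyl diacetate | CC(=O)O[C@@H]1C[C@@H]2[C@@H](C)[C@H](OC(C)=O)C/C(=C(/C)CO)[C@@H]2C=C1C
A1 | alternative 1 | (4R,5R)-5-(tert-butyldimethylsilyloxy)-4-methylcyclohex-2-en-1-one | C[C@@H]1C=CC(=O)C[C@H]1O[Si](C)(C)C(C)(C)C
A2 | alternative 1 | 2-methyl-3-(trimethylsilyloxy)buta-1,3-diene | C=C(C)C(=C)O[Si](C)(C)C
A3 | alternative 1 | cis-fused Diels–Alder adduct, 9-(tert-butyldimethylsilyloxy)-3-(trimethylsilyloxy)-11,12,13-trinorcadin-3-en-7-one (1R,6R,9R,10R) | C[Si](C)(C)OC1=C(C)C[C@H]2C(=O)C[C@@H](O[Si](C)(C)C(C)(C)C)[C@H](C)[C@H]2C1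
A4 | alternative 2 | cyclisation precursor: methyl carbonate at C6 (trans to the side chain) of 3-O-TBS-carveol carrying the C10–C9(OAc)–C8–C7≡C11–C12(OTBS) chain at C1 | COC(=O)O[C@H]1C=C(C)[C@H](O[Si](C)(C)C(C)(C)C)C[C@@H]1[C@@H](C)[C@H](OC(C)=O)CC#CCO[Si](C)(C)C(C)(C)C
A5 | alternative 3 | artemisinic acid | C[C@@H]1CC[C@H]([C@@H]2[C@H]1CCC(=C2)C)C(=C)C(=O)O
A6 | alternative 3 | enantiomer of 25 | CC(=O)O[C@H]1C[C@H]2[C@H](C)[C@@H](OC(C)=O)C/C(=C(/C)COC=O)[C@H]2C=C1C
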